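I decide to time this flask by counting turnovers, and I start from the alpha run, which has the flask's substrate charge and half its enzyme.

| flask | substrate | enzyme | remark | time |
|---|---|---|---|---|
| eta | 14 mM | 5 µM | run made earlier |  |
| theta | 22 mM | 5 µM | run made earlier |  |
| alpha | 10 mM | 2.5 µM | run made earlier |  |
| flask | 10 mM | 5.0 µM |  | 6.0 h |

| run | time / h | target / % | substrate / % |
|---|---|---|---|
| eta | 0.500 | 6.0 | 89.1 |
| eta | 0.833 | 9.4 | 83.0 |
| eta | 1.00 | 9.3 | 80.2 |
| eta | 1.50 | 10.5 | 70.3 |
| eta | 2.50 | 11.4 | 53.7 |
| eta | 4.00 | 8.2 | 35.1 |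
| theta | 0.500 | 2.7 | 91.6 |
| theta | 0.833 | 3.7 | 85.5 |
| theta | 1.00 | 5.8 | 84.4 |
| theta | 1.50 | 8.0 | 74.2 |
| theta | 2.50 | 6.0 | 61.8 |
| theta | 4.00 | 7.8 | 44.1 |
| alpha | 0.500 | 2.5 | 91.7 |
| alpha | 0.833 | 4.9 | 88.1 |
| alpha | 1.33 | 4.3 | 79.5 |
| alpha | 2.00 | 5.1 | 72.0 |
| alpha | 4.00 | 6.7 | 49.9 |

(readings scatter by 1 percentage point)

- the best time, 6.0 h at the latest, for target
- the amount of target, in percent of the substrate charged, at that time

- the earlier runs were read with a standard deviation of 1 percentage point

In the alpha table, the first row reads 664 h⁻¹, counted as substrate lost per enzyme per hour, by whatever route. The last row reads a lower average from the start, 501 h⁻¹. This average is my pace, a turnover frequency.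

The highest target reading of the eta run, 11.4%, stands with 53.7% of its substrate left, against 49.9% left in alpha's last row. So I take the share of substrate lost by that alpha row as a rough mark for the peak, with the scatter of the readings on it. At this pace and with twice the enzyme, the flask loses that share of its substrate at 2.00 h, and that is my time for its peak.

The forecast says 12% at 1.9 h, a little earlier than my time, on the ground that “selectivity seems to improve with more enzyme and less substrate”.

The flask gives 13.0% at 2.12 h.

    substrate + enzyme → target + enzyme, rate k1*[substrate]^2*[enzyme]/(1 + ([substrate]/Kh1)^2) (4.80 mM, k = 1.80 × 10⁷ M⁻² h⁻¹)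
    target → over-reaction product (k = 0.910 h⁻¹)
    substrate → uncatalysed product (k = 0.0860 h⁻¹)

By 2.12 h the flask has lost 44.8% of its substrate, where my pace gives 53.1%. The half-life of target on its way to over-reaction product is 0.76 h, short against 6.0 h. Target is made 1.07 times as fast as it is used up at 1.89 h, and 0.599 times as fast at 6.00 h. Less enzyme overturns the 13.0%: the neighbour flask with 2.00 µM loses 63.3% of its substrate by 6.0 h, against 60.1% by my pace, and its best target is 5.86%.

All runs are simulated for substances that don't exist; scatter was added.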